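Z goes slowly, so I began by asking how much of its life a run of 80 min holds.

| setting | teal | grey | Thursday's | Friday's | Tuesday's | Wednesday's |
|---|---|---|---|---|---|---|
| Z | 0.28 M | 2.6 M | 0.40 M | 0.80 M | 1.5 M | 3.0 M |
| remark | run made earlier | run made earlier |  |  |  |  |
| time |  |  | 80 min | 80 min | 80 min | 80 min |

- percentages count the Z that a species holds: one G or D counts as two
- L is meant together with its Q
- solid, in amounts per volume of the solution: Q
- on the list of suspects stand: Z -> L; 2 Z -> G; Q <-> L; Z + L -> D
- the concentration of L that is asked is that of its free form alone
- "hardly changes" means that all values lie within two and a half points (for a concentration: within two and a half percent of the largest)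

- [L] (only what is free in solution) at the end for Thursday's, Friday's, Tuesday's, Wednesday's, in this order
- how that number moves from the first to the last of them (rises, then falls / falls all the way / rises all the way / falls, then rises / hardly changes)

| run | time / min | L / % |
|---|---|---|
| teal | 3.00 | 7 |
| teal | 5.00 | 12 |
| teal | 8.00 | 24 |
| teal | 15.0 | 35 |
| teal | 25.0 | 47 |
| teal | 40.0 | 59 |
| grey | 2.50 | 5 |
| grey | 8.00 | 14 |
| grey | 15.0 | 18 |
| grey | 20.0 | 20 |
| grey | 30.0 | 21 |
| grey | 40.0 | 27 |

(scatter of a reading: 1.5 percentage points)

Set side by side at 40.0 min, the two tables part: the teal run stands at 59% and the grey at 27%, although grey was charged with 2.6 M against teal's 0.28 M. A step of higher order in Z does this, and two Z going to G stands on the list of suspects.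

The dilute teal run therefore gave me my clock. Its row at 15.0 min reads 35%, and reckoned as first-order that is a half-life of Z of 24.1 min, a reading with the scatter of its point. I carried one quantity from it: the count of half-lives in a run, the run time over that half-life, which came to 3.31. That count leaves about 10.1% of the Z charged. I took this as the high side, with the step to G drawing on Z besides.

So I expected each flask to be past its making at the end, and the question became how its L divides between solution and crystals. The readings count L with its Q. The teal run already holds 0.165 M of the two together at 40.0 min, and the grey 0.702 M. Whether crystals stood in a flask, and at what free level, these readings cannot give, so my own reckoning stopped there, without a row of numbers.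

The forecast gave 0.25 M, 0.4 M, 0.57 M and 0.78 M, so that the number rises all the way, and it noted that the readings “cannot reveal a solubility limit”.

The flasks gave 0.160 M, 0.160 M, 0.160 M and 0.160 M: the number hardly changes.

    Z → L (k = 0.0352 min⁻¹)
    2 Z → G (k = 0.0408 L mol⁻¹ min⁻¹)
    Q ⇌ L, rate k3*(cs3 - [L]) while solid is left; crystals form when [L] > cs3 (solubility = 0.160 M, k = 2.99 min⁻¹)
    Z + L → D (k = 0.00862 L mol⁻¹ min⁻¹)

The count held on Thursday's flask, where Z stood at 2.93% after 80.0 min, below my 10.1%, and a tenfold time makes no difference to its free L. On Wednesday's flask Z stood lower still, at 0.730%. What holds the row level is the ceiling on dissolved L, its solubility: taking it away lifts Wednesday's free L from 0.160 M to 0.756 M.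

(The data were computed with constants of no real substance; scatter was added.)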